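Late in the three runs, left-handed product stands above 0.5 of the charge (61.0%, 65.7%, 63.5%), so right-handed substrate must be turning into left-handed substrate: a dynamic kinetic resolution.

| flask | left-handed substrate | right-handed substrate | partner | free catalyst | remark | time |
|---|---|---|---|---|---|---|
| north-west | 0.73 M | 0.73 M | 2.2 equiv | 0.2 mol% | run made earlier |  |
| east | 1.1 M | 1.1 M | 2.2 equiv | 0.2 mol% | run made earlier |  |
| south | 0.52 M | 0.52 M | 3.3 equiv | 0.2 mol% | run made earlier |  |
| flask | 0.52 M | 0.52 M | 2.20 equiv | 0.2 mol% |  | 2.0 d |



| run | time / d | left-handed product / % | right-handed substrate / % |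
|---|---|---|---|
| north-west | 0.625 | 45.5 | 30.6 |
| north-west | 1.25 | 53.9 | 23.1 |
| north-west | 1.67 | 56.5 | 19.9 |
| north-west | 2.50 | 61.0 | 17.1 |
| east | 0.333 | 47.7 | 34.2 |
| east | 0.833 | 57.3 | 21.5 |
| east | 1.67 | 62.3 | 14.8 |
| east | 2.50 | 65.7 | 12.5 |
| south | 0.208 | 28.8 | 43.4 |
| south | 0.417 | 38.8 | 37.5 |
| south | 1.04 | 53.5 | 26.0 |
| south | 2.50 | 63.5 | 15.2 |

(scatter of a reading: 0.5 percentage points)

- free catalyst is single-handed; left-handed substrate and right-handed substrate are mirror images of each other, charged as a racemate, each of them at the stated concentration

Mirror images that interconvert head for equal amounts, so a late reading offers a gap: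

gap = whole charge − left-handed product − 2 × right-handed substrate

north-west, 2.50 d: 4.80%
east, 2.50 d: 9.30%
south, 2.50 d: 6.10%

The gap equals right-handed product minus the lag of left-handed substrate behind right-handed substrate, so it is a floor for that product. Pooled over the runs:

leak = sum of gaps / sum of left-handed product = 0.106

This leak, a floor read off the runs for right-handed product formed per left-handed product, is the carried quantity.

- concentration of left-handed product at 2.0 d, in M
- concentration of right-handed substrate at 2.0 d, in M
- concentration of right-handed product at 2.0 d, in M

In the readings the pace goes with partner concentration: south, with less substrate than the other runs but 1.07 times north-west's partner concentration, reaches 53.5% left-handed product by 1.04 d, north-west 53.9% by 1.25 d. North-west needs 1.67 d for 56.5% and east 0.833 d for 57.3%, a factor of 2.00 for 1.51 times the partner concentration. South has 1.50 times the flask's, so the flask at 2.0 d should resemble south near 1.000 d, where the 1.04 d reading shows 53.5% left-handed product and 26.0% right-handed substrate.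

Two ways then give right-handed product in the flask:

gap at that stage: −5.50%
leak × left-handed product: 5.68%

A negative amount is impossible, so the mid-run gap cheats: there left-handed substrate lags. This reckoning commits to the second figure, 0.0591 M.

The forecast gives 0.55 M left-handed product, 0.265 M right-handed substrate and 0.19 M right-handed product, more right-handed product than this reckoning, with “left-handed substrate probably only a few percent late on”.

The flask gives 0.525 M left-handed product, 0.244 M right-handed substrate and 0.0658 M right-handed product.

    2 free catalyst → spent catalyst (k = 0.650 M⁻¹ min⁻¹)
    left-handed substrate ⇌ right-handed substrate (k = 7.40 × 10⁻⁴ min⁻¹)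
    partner + free catalyst + left-handed substrate → free catalyst + left-handed product (k = 2.10 M⁻² min⁻¹)
    2 partner → self-condensation product (k = 5.00 × 10⁻⁵ M⁻¹ min⁻¹)
    partner + free catalyst + right-handed substrate → free catalyst + right-handed product (k = 0.190 M⁻² min⁻¹)

At 2.0 d the flask holds 19.7% left-handed substrate and 6.32% right-handed product. The substrates relax into each other with a half-life of 0.325 d, far shorter than the 27 d half-life of right-handed substrate on its path to right-handed product at that time. The leak on the flask's 50.5% left-handed product gives 5.35% right-handed product. At 2.00 d the neighbouring flask with 0.880 equiv of partner holds 26.3% left-handed product, for which the leak gives 2.79%, and it holds 2.71% right-handed product.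

The runs stem from a simulated flask for substances that don't exist, and the scatter is random.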